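**Plan**
- Retrosynthesis: after removal of the two benzyl ethers and the 7-O-methyl group, ring A is cut at C7–C8 and C5–C6. This leaves a fully substituted 4-pyranone-3-carboxylate (ring C already carrying ring B) and methyl methoxyacetate.
- Enabling feature: in ring A, C5 and C7 are at the carbonyl oxidation level and are separated by the methoxylated carbons C6 and C8, so C5–C6 and C7–C8 are two head-to-tail methoxyacetyl units. The C5 hydroxyl is tied to the C4 carbonyl by a hydrogen bond, which later tells it apart from the C7 hydroxyl.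
- The pyranone is cut at its ring C–O bond and at the aroyl C–C bond, back to an open-chain triketo ester. This comes from methyl 4-methoxyacetoacetate, methoxyacetyl chloride and a ring B N-methoxy-N-methylamide (four steps from 3,4-bis(benzyloxy)benzaldehyde).
- Forward order: ring B piece, open-chain triketo ester, ring C by cyclodehydration, ring A by Claisen–Dieckmann annulation, 7-O-methylation, hydrogenolysis.
- Stereochemistry: the target has no stereocentre; only regiochemistry matters, and it follows from connectivity and from the C5–OH···O=C4 hydrogen bond.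

Key step: step 8

Remark: enolisable polycarbonyl compounds are named and drawn as keto tautomers, and lithium salts formed in the flask are drawn in neutral form.

**Step 1**
Reactants: 1 3,4-bis(benzyloxy)benzaldehyde
Product: 3 3,4-bis(benzyloxy)phenol, via aryl formate 2 (not isolated)
Conditions: mCPBA, CH2Cl2, 0 °C to rt; then K2CO3 (cat.), MeOH, rt
Reagents that add atoms: 3-chloroperoxybenzoic acid (mCPBA), O=C(OO)c1cccc(Cl)c1
Why: Baeyer–Villiger oxidation (Dakin-type) in which the electron-rich aryl group migrates in the Criegee intermediate to give formate 2, which catalytic carbonate in methanol transesterifies to the phenol while the benzyl ethers are untouched.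

**Step 2**
Reactants: 3 3,4-bis(benzyloxy)phenol
Product: 4 1,2-bis(benzyloxy)-4-methoxybenzene
Conditions: MeI, K2CO3, acetone, reflux
Reagents that add atoms: iodomethane, CI
Why: Williamson ether synthesis in which the phenoxide formed with K2CO3 is alkylated by iodomethane in an SN2 reaction, no other acidic site being present.

**Step 3**
Reactants: 4 1,2-bis(benzyloxy)-4-methoxybenzene
Product: 5 1,2-bis(benzyloxy)-4-bromo-5-methoxybenzene
Conditions: NBS, MeCN, 0 °C to rt
Reagents that add atoms: N-bromosuccinimide, O=C1CCC(=O)N1Br
Why: Electrophilic aromatic bromination at the one unhindered carbon that is ortho to the methoxy group and para to a benzyloxy group, the outcome expected for 1,2,4-trialkoxybenzenes, whereas the only other doubly activated carbon lies between two substituents.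

**Step 4**
Reactants: 5 1,2-bis(benzyloxy)-4-bromo-5-methoxybenzene
Product: 7 4,5-bis(benzyloxy)-N,2-dimethoxy-N-methylbenzamide, via aryllithium 6 (not isolated)
Conditions: n-BuLi, THF, −78 °C; then added to ClC(O)N(OMe)Me (1.5 equiv), THF, −78 to 0 °C
Reagents that add atoms: N-methoxy-N-methylcarbamoyl chloride, CON(C)C(Cl)=O
Why: Bromine–lithium exchange at −78 °C outpaces benzylic deprotonation, and inverse addition lets the aryllithium undergo acyl substitution on the far more electrophilic carbamoyl chloride before it can attack the amide product.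

**Step 5**
Reactants: 8 methyl 4-methoxyacetoacetate; 9 methoxyacetyl chloride
Product: 10 methyl 4-methoxy-2-(methoxyacetyl)-3-oxobutanoate
Conditions: MgCl2 (1 equiv), pyridine (2 equiv), CH2Cl2, 0 °C to rt; aq. HCl work-up
Reagents that add atoms: none
Why: Soft-enolisation C-acylation of a β-keto ester, in which MgCl2 chelation lets pyridine form the magnesium enolate and this is acylated at carbon by the acid chloride.

**Step 6**
Reactants: 10 methyl 4-methoxy-2-(methoxyacetyl)-3-oxobutanoate; 7 4,5-bis(benzyloxy)-N,2-dimethoxy-N-methylbenzamide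
Product: 12 methyl 5-[4,5-bis(benzyloxy)-2-methoxyphenyl]-4-methoxy-2-(methoxyacetyl)-3,5-dioxopentanoate, via lithium hemiaminal adduct 11 (not isolated)
Conditions: 10 (1.3 equiv), LiN(iPr)2 (2.7 equiv), THF, −78 to −20 °C; then 7, −78 to 0 °C; 1 M HCl
Reagents that add atoms: none
Why: γ-Acylation of a β-dicarbonyl dianion, in which the second equivalent of amide deprotonates one of the two symmetry-equivalent methoxymethylene groups of the tricarbonyl monoanion, the terminal carbanion adds to the N-methoxy-N-methylamide, and chelated adduct 11 holds the ketone oxidation level until the acidic quench.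

**Step 7**
Reactants: 12 methyl 5-[4,5-bis(benzyloxy)-2-methoxyphenyl]-4-methoxy-2-(methoxyacetyl)-3,5-dioxopentanoate
Product: 13 methyl 6-[4,5-bis(benzyloxy)-2-methoxyphenyl]-5-methoxy-2-(methoxymethyl)-4-oxo-4H-pyran-3-carboxylate
Conditions: p-TsOH·H2O (cat.), toluene, reflux, Dean–Stark
Reagents that add atoms: none
Why: Acid-catalysed cyclodehydration of a 1,3,5-triketone, in which the enol oxygen of one outer ketone adds to the other outer ketone and water is lost to give the 4-pyranone, the ketone being a better electrophile than the ester under acid and water removal making the closure irreversible.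

**Step 8**
Reactants: 13 methyl 6-[4,5-bis(benzyloxy)-2-methoxyphenyl]-5-methoxy-2-(methoxymethyl)-4-oxo-4H-pyran-3-carboxylate; 14 methyl methoxyacetate
Product: 16 4',5'-bis(benzyloxy)-5,7-dihydroxy-3,6,8,2'-tetramethoxyflavone, via acyclic Claisen ketone 15 (not isolated)
Conditions: LiN(iPr)2 (1.1 equiv), THF, −78 °C; 14 (1.5 equiv), −78 to −20 °C; LiN(iPr)2 (2.2 equiv), −78 to 20 °C; 1 M HCl
Reagents that add atoms: none
Why: Proposed new method: LiN(iPr)2 should deprotonate the 2-methoxymethyl group of 13, whose hydrogens are vinylogously acidified by the C4 carbonyl and the C3 ester, and the carbanion attacks the carbonyl of 14 to form C7–C8 and give ketone 15 as its enolate, the expelled LiOMe relaying protons so that the more acidic product does not stall the condensation. The second charge of amide then removes a proton from the terminal methoxymethylene of 15, and this carbanion closes onto the ring ester in a 6-exo-trig Dieckmann acylation (C5–C6), after which the cyclic trione tautomerises irreversibly to the aromatic 5,7-diol and pulls both equilibria forward. The nearest precedent is the one-flask acylation–cyclisation of lithiated ortho-toluate esters with esters, which gives arene-1,3-diols, taken together with the known lateral lithiation and acylation of 2-alkyl-4-pyranones. No stereocentre is formed. The step needs chemoselective side-chain deprotonation and C-acylation at the exocyclic carbon; the substrate secures this because C2 and C6 of the pyranone are both fully substituted, leaving no open position for addition of amide or methoxide, and because reaction through ring carbon C3 would break the pyranone conjugation. Ring A regiochemistry is fixed by connectivity (ester carbon becomes C5, methoxymethyl carbon becomes C8), and staging the base keeps free amide away from enolisable 14 during the intermolecular condensation.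

**Step 9**
Reactants: 16 4',5'-bis(benzyloxy)-5,7-dihydroxy-3,6,8,2'-tetramethoxyflavone
Product: 17 4',5'-bis(benzyloxy)-5-hydroxy-3,6,7,8,2'-pentamethoxyflavone
Conditions: MeI (1.1 equiv), K2CO3 (1.2 equiv), acetone, 40 °C
Reagents that add atoms: iodomethane, CI
Why: Williamson methylation made regioselective by the hydrogen bond between the C5 hydroxyl and the C4 carbonyl, which lowers the acidity and nucleophilicity of that hydroxyl so that one equivalent of base and iodomethane reacts at the free C7 phenoxide.

**Step 10**
Reactants: 17 4',5'-bis(benzyloxy)-5-hydroxy-3,6,7,8,2'-pentamethoxyflavone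
Product: 18 5,4',5'-trihydroxy-3,6,7,8,2'-pentamethoxyflavone
Conditions: H2 (1 atm), 10% Pd/C, EtOAc–MeOH, rt
Reagents that add atoms: none
Why: Catalytic hydrogenolysis of the two benzyl aryl ethers over Pd/C, under which the tetrasubstituted C2=C3 bond of the flavone, the aryl methyl ethers and the chelated phenol are inert.

**Compound list**
1 | 3,4-bis(benzyloxy)benzaldehyde | O=Cc1ccc(OCc2ccccc2)c(OCc2ccccc2)c1 | starting material
2 | 3,4-bis(benzyloxy)phenyl formate | O=COc1ccc(OCc2ccccc2)c(OCc2ccccc2)c1 | intermediate (not isolated)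
3 | 3,4-bis(benzyloxy)phenol | Oc1ccc(OCc2ccccc2)c(OCc2ccccc2)c1 | intermediate
4 | 1,2-bis(benzyloxy)-4-methoxybenzene | COc1ccc(OCc2ccccc2)c(OCc2ccccc2)c1 | intermediate
5 | 1,2-bis(benzyloxy)-4-bromo-5-methoxybenzene | COc1cc(OCc2ccccc2)c(OCc2ccccc2)cc1Br | intermediate
6 | [4,5-bis(benzyloxy)-2-methoxyphenyl]lithium | [Li]c1cc(OCc2ccccc2)c(OCc2ccccc2)cc1OC | intermediate (not isolated)
7 | 4,5-bis(benzyloxy)-N,2-dimethoxy-N-methylbenzamide | CON(C)C(=O)c1cc(OCc2ccccc2)c(OCc2ccccc2)cc1OC | intermediate
8 | methyl 4-methoxyacetoacetate (methyl 4-methoxy-3-oxobutanoate) | COCC(=O)CC(=O)OC | starting material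
9 | methoxyacetyl chloride | COCC(=O)Cl | starting material
10 | methyl 4-methoxy-2-(methoxyacetyl)-3-oxobutanoate | COCC(=O)C(C(=O)OC)C(=O)COC | intermediate
11 | methyl 5-[4,5-bis(benzyloxy)-2-methoxyphenyl]-5-hydroxy-4-methoxy-5-[methoxy(methyl)amino]-2-(methoxyacetyl)-3-oxopentanoate (present as its lithium salt) | COCC(=O)C(C(=O)OC)C(=O)C(OC)C(O)(N(C)OC)c1cc(OCc2ccccc2)c(OCc2ccccc2)cc1OC | intermediate (not isolated)
12 | methyl 5-[4,5-bis(benzyloxy)-2-methoxyphenyl]-4-methoxy-2-(methoxyacetyl)-3,5-dioxopentanoate | COCC(=O)C(C(=O)OC)C(=O)C(OC)C(=O)c1cc(OCc2ccccc2)c(OCc2ccccc2)cc1OC | intermediate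
13 | methyl 6-[4,5-bis(benzyloxy)-2-methoxyphenyl]-5-methoxy-2-(methoxymethyl)-4-oxo-4H-pyran-3-carboxylate | COCc1oc(-c2cc(OCc3ccccc3)c(OCc3ccccc3)cc2OC)c(OC)c(=O)c1C(=O)OC | intermediate
14 | methyl methoxyacetate | COCC(=O)OC | starting material
15 | methyl 6-[4,5-bis(benzyloxy)-2-methoxyphenyl]-2-(1,3-dimethoxy-2-oxopropyl)-5-methoxy-4-oxo-4H-pyran-3-carboxylate (present as its lithium enolate) | COCC(=O)C(OC)c1oc(-c2cc(OCc3ccccc3)c(OCc3ccccc3)cc2OC)c(OC)c(=O)c1C(=O)OC | intermediate (not isolated)
16 | 4',5'-bis(benzyloxy)-5,7-dihydroxy-3,6,8,2'-tetramethoxyflavone | COc1cc(OCc2ccccc2)c(OCc2ccccc2)cc1-c1oc2c(OC)c(O)c(OC)c(O)c2c(=O)c1OC | intermediate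
17 | 4',5'-bis(benzyloxy)-5-hydroxy-3,6,7,8,2'-pentamethoxyflavone | COc1cc(OCc2ccccc2)c(OCc2ccccc2)cc1-c1oc2c(OC)c(OC)c(OC)c(O)c2c(=O)c1OC | intermediate
18 | 5,4',5'-trihydroxy-3,6,7,8,2'-pentamethoxyflavone | COc1cc(O)c(O)cc1-c1oc2c(OC)c(OC)c(OC)c(O)c2c(=O)c1OC | target

**Step count**
Total: 10 steps. Longest linear sequence: 9 steps (steps 1–4 and 6–10); step 5 is a one-step side branch.

**Steps most likely to fail**

1. Step 8 (proposed new method). Proton exchange between the pyranone carbanion and enolisable 14 may outrun C-acylation, liberated methoxide may open the pyranone ring, or the second enolate may fail to close onto the charge-deactivated ring ester. The fallback gives up the open-chain construction of ring A and uses known flavone chemistry on a pre-formed pentaoxygenated benzene; it sets out from bromide 5 and comes back at target 18.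
   - Aryllithium 6, generated from 5 as in step 4, is quenched with DMF to give 4,5-bis(benzyloxy)-2-methoxybenzaldehyde F1.
   - Claisen–Schmidt condensation of F1 with commercially available 1-(2-hydroxy-3,4,5,6-tetramethoxyphenyl)ethanone (CC(=O)c1c(O)c(OC)c(OC)c(OC)c1OC; KOH, EtOH) should give (E)-3-[4,5-bis(benzyloxy)-2-methoxyphenyl]-1-(2-hydroxy-3,4,5,6-tetramethoxyphenyl)prop-2-en-1-one F2.
   - Oxidative cyclisation with catalytic iodine in hot DMSO should give 4',5'-bis(benzyloxy)-5,6,7,8,2'-pentamethoxyflavone F3.
   - Epoxidation of the C2=C3 bond with dimethyldioxirane and acid-promoted opening should give 4',5'-bis(benzyloxy)-3-hydroxy-5,6,7,8,2'-pentamethoxyflavone F4.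
   - Methylation (MeI, K2CO3) should give 4',5'-bis(benzyloxy)-3,5,6,7,8,2'-hexamethoxyflavone F5.
   - BCl3 with pentamethylbenzene in CH2Cl2 (−78 to 0 °C) should cleave the carbonyl-chelated 5-O-methyl group and both benzyl ethers in one operation, which arrives at 18.

2. Step 6. The second deprotonation of the tricarbonyl monoanion may be incomplete, or addition of the secondary α-methoxy carbanion to the hindered, electron-rich amide may be so slow that the dianion is lost by proton transfer on warming. The fallback replaces acyl transfer by an aldol addition followed by oxidation; it sets out from 5 and 10 and comes back at 12.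
   - 4,5-Bis(benzyloxy)-2-methoxybenzaldehyde F1 (from 5 through 6 and DMF, as above) is added at −78 °C to the dianion of 10; the much more electrophilic and unhindered aldehyde should give methyl 5-[4,5-bis(benzyloxy)-2-methoxyphenyl]-5-hydroxy-4-methoxy-2-(methoxyacetyl)-3-oxopentanoate F6.
   - Oxidation of the electron-rich benzylic alcohol with MnO2 in CH2Cl2 should then give 12.

3. Step 7. The aryl ketone enol may close onto the ester with loss of methanol (lactonisation to a 2-pyranone) instead of dehydrating between the two outer ketones, and hot acid may strip benzyl ethers. The fallback moves the ring closure to a more electrophilic carbon and needs only a single deprotonation; it sets out from 10 and 7 and comes back at 13.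
   - O-Methylation of the enol of 10 with trimethylsilyldiazomethane (toluene–MeOH) should give methyl 3,4-dimethoxy-2-(methoxyacetyl)but-2-enoate F7.
   - Deprotonation with LiN(iPr)2 (1.1 equiv, THF, −78 °C) and acylation with 7 should give methyl 2-{3-[4,5-bis(benzyloxy)-2-methoxyphenyl]-2-methoxy-3-oxopropanoyl}-3,4-dimethoxybut-2-enoate F8.
   - Brief treatment with trifluoroacetic acid in CH2Cl2 at rt should close the ring by addition–elimination of the aryl ketone enol oxygen at the methoxy-bearing alkene carbon, which is far more electrophilic than the ester, and deliver 13.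

**Further compounds**
F1 | step 8 | 4,5-bis(benzyloxy)-2-methoxybenzaldehyde | COc1cc(OCc2ccccc2)c(OCc2ccccc2)cc1C=O
F2 | step 8 | (E)-3-[4,5-bis(benzyloxy)-2-methoxyphenyl]-1-(2-hydroxy-3,4,5,6-tetramethoxyphenyl)prop-2-en-1-one | COc1cc(OCc2ccccc2)c(OCc2ccccc2)cc1/C=C/C(=O)c1c(O)c(OC)c(OC)c(OC)c1OC
F3 | step 8 | 4',5'-bis(benzyloxy)-5,6,7,8,2'-pentamethoxyflavone | COc1cc(OCc2ccccc2)c(OCc2ccccc2)cc1-c1cc(=O)c2c(OC)c(OC)c(OC)c(OC)c2o1
F4 | step 8 | 4',5'-bis(benzyloxy)-3-hydroxy-5,6,7,8,2'-pentamethoxyflavone | COc1cc(OCc2ccccc2)c(OCc2ccccc2)cc1-c1oc2c(OC)c(OC)c(OC)c(OC)c2c(=O)c1O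
F5 | step 8 | 4',5'-bis(benzyloxy)-3,5,6,7,8,2'-hexamethoxyflavone | COc1cc(OCc2ccccc2)c(OCc2ccccc2)cc1-c1oc2c(OC)c(OC)c(OC)c(OC)c2c(=O)c1OC
F6 | step 6 | methyl 5-[4,5-bis(benzyloxy)-2-methoxyphenyl]-5-hydroxy-4-methoxy-2-(methoxyacetyl)-3-oxopentanoate | COCC(=O)C(C(=O)OC)C(=O)C(OC)C(O)c1cc(OCc2ccccc2)c(OCc2ccccc2)cc1OC
F7 | step 7 | methyl 3,4-dimethoxy-2-(methoxyacetyl)but-2-enoate | COCC(OC)=C(C(=O)OC)C(=O)COC
F8 | step 7 | methyl 2-{3-[4,5-bis(benzyloxy)-2-methoxyphenyl]-2-methoxy-3-oxopropanoyl}-3,4-dimethoxybut-2-enoate | COCC(OC)=C(C(=O)OC)C(=O)C(OC)C(=O)c1cc(OCc2ccccc2)c(OCc2ccccc2)cc1OC
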